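**Retrosynthetic overview**
1. Spongiane numbering is used. Ring A is C1–C5/C10, ring B is C5–C10, and ring D is O/C13–C16. C11 is the CHO on C9 and C12 is the CH2OAc on C13.
2. Late stage: the C13=C16 enol ether comes from a selenoxide elimination at C16, and the C15 and C12 acetates come from a C16 lactone that carries a C15 menthyl acetal. The C8–C14 bond is cut to a tertiary C8 radical (H-atom transfer to C7=C8 of silylated (−)-drimenol) and (5S)-5-(d-menthyloxy)furan-2(5H)-one, which delivers ring D already closed.
3. Drimenol goes back (C11 by Wittig reaction and hydroboration) to 11-nordrim-7-en-9-one. Its ring A is cut at C3–C4, by a hydroalkylative closure of an isopropenyl group on C5 onto a 3-iodopropyl arm on C10. Both arms are set trans on (R)-carvone by two enolate alkylations.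
4. Enabling feature: C4 is a gem-dimethyl quaternary carbon bonded to the C5 methine, and ring A carries no heteroatom. C4 is therefore the Markovnikov radical of an isopropenyl group at C5, which carvone already carries with the correct C5 configuration, and a traceless C(sp3)–C(sp3) closure leaves nothing to remove.
5. Ring order: ring B (from carvone) and ring D (from the furanone) are bought closed. Ring A is the only ring the route closes, so no ring is closed after it.

Key step: step 3

Remark: α/β descriptors refer to the usual drimane/spongiane drawing (C10 methyl β). Transient stereocentres at C10 (compound 3) and C16 (compounds 17, 18, F8) are epimer mixtures that converge later.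
Remark: (5S)-5-(d-menthyloxy)furan-2(5H)-one, the crystalline acetal of 5-hydroxyfuran-2(5H)-one and (+)-menthol, is taken as a catalogue compound.

**Step 1**
Reactants: 1 (R)-(−)-carvone
Product: 3 6-methylcarvone, via lithium dienolate 2 (not isolated)
Conditions: LiN(iPr)2, THF, −78 °C; MeI, −78 → 0 °C
Reagents that add atoms: methyl iodide, CI; lithium diisopropylamide, CC(C)N([Li])C(C)C (lithium stays only in 2)
Why: Kinetic enolate alkylation: the amide base removes the α′-proton at C10 (carvone C6) of the cross-conjugated enone and the dienolate is C-methylated by SN2; the new C10 centre (mainly methyl trans to the C5 isopropenyl group) is flattened again in step 2, so its composition does not matter, and C5 is untouched.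

**Step 2**
Reactants: 3 6-methylcarvone; 4 1,3-diiodopropane
Product: 6 iodopropyl dialkylcarvone, via lithium dienolate 5 (not isolated)
Conditions: LiN(iPr)2, THF/DMPU, −78 °C; 4 (5 equiv), −78 → 0 °C
Reagents that add atoms: lithium diisopropylamide, CC(C)N([Li])C(C)C (lithium stays only in 5)
Why: Second kinetic α′-enolate alkylation: only C10–H is removed, and the primary iodide (in excess, so that one C–I bond survives) is attacked on the enolate face opposite the neighbouring C5 isopropenyl group, which sets quaternary C10 with the C1–C3 arm trans to isopropenyl and the C20 methyl cis to it, the relative configuration of a trans ring fusion.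

**Step 3**
Reactants: 6 iodopropyl dialkylcarvone
Product: 8 11-nordrim-7-en-9-one, via tertiary C4 radical 7 (not isolated)
Conditions: Mn(dpm)3 (20 mol %), Ni(acac)2 (10 mol %), PhSiH2(OiPr), K2CO3, ClCH2CH2Cl/propylene carbonate, 0.02 M, 23 °C
Reagents that add atoms: none
Why: Proposed new method: a manganese hydride formed from Mn(dpm)3 and the silane transfers a hydrogen atom to the CH2 terminus of the electron-rich 1,1-disubstituted isopropenyl group (Markovnikov), which turns that carbon into the second C4 methyl group and gives tertiary radical 7, while low-valent nickel formed in the same medium converts the primary C3–I bond into an alkylnickel that captures the C4 radical and, as a trivalent dialkylnickel, forms C3–C4 by reductive elimination. The closest known reaction type is the intermolecular Mn/Ni dual-catalysed Markovnikov hydroalkylation of unactivated 1,1-disubstituted alkenes with primary alkyl iodides, which builds aliphatic quaternary carbons; new here are the ring-closing format and the enone bystander. Ring A closes as a six-membered ring through a seven-membered nickelacycle (radical capture, then reductive elimination, so no exo/endo choice arises because no π bond is attacked), starting from the favoured conformer in which the isopropenyl and iodopropyl arms are both equatorial and gauche, which maps directly onto the trans-decalin. No stereocentre is created, since C4 ends with two methyl groups, and the trans fusion is inherited from C5 (carvone) and C10 (step 2), which the step does not touch. The step needs H-atom transfer to the isopropenyl group rather than to C7=C8, which should be secured because C7=C8 is an electron-poor, trisubstituted, α-methyl enone bond and the medium is alcohol-free, and it needs nickel capture to outrun reduction, which the tether secures by holding C3 next to C4. Radical 7 has no competing cyclisation (C7 would need a four-membered ring, C8 is the electronically mismatched α-carbon) and dilution suppresses intermolecular Giese addition, so one operation delivers the gem-dimethyl quaternary carbon, ring A and the complete drimane bicycle with nothing to remove.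

**Step 4**
Reactants: 8 11-nordrim-7-en-9-one
Product: 9 drima-7,9(11)-diene
Conditions: Ph3PCH3Br, KOtBu, toluene, 80 °C
Reagents that add atoms: methyltriphenylphosphonium bromide, C[P+](c1ccccc1)(c1ccccc1)c1ccccc1.[Br-]
Why: Wittig methylenation: the small non-stabilised ylide adds 1,2 to the C9 carbonyl, which has a quaternary C10 and an sp2 C8 as neighbours, so α-enolisation and epimerisation cannot compete; no stereocentre is formed.

**Step 5**
Reactants: 9 drima-7,9(11)-diene
Product: 11 (−)-drimenol, via B-drimenyl-9-BBN 10 (not isolated)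
Conditions: 9-BBN, THF, 0 → 23 °C; NaOH, H2O2, 0 °C
Reagents that add atoms: 9-borabicyclo[3.3.1]nonane, B1C2CCCC1CCC2 (boron stays only in 10); hydrogen peroxide, OO
Why: Hydroboration–oxidation: 9-BBN places boron on the unhindered terminal C11 of the 1,1-disubstituted alkene, ignores the trisubstituted C7=C8 bond, and delivers hydrogen to C9 from the α face opposite the axial C10 methyl group, which sets C9 (H α, CH2OH β-equatorial); the oxidation proceeds with retention.

**Step 6**
Reactants: 11 (−)-drimenol
Product: 12 drimenyl TBDPS ether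
Conditions: TBDPSCl, imidazole, DMF, 23 °C
Reagents that add atoms: tert-butyl(chloro)diphenylsilane, CC(C)(C)[Si](Cl)(c1ccccc1)c1ccccc1
Why: Silylation of the primary alcohol; this silyl group is chosen because it should survive the base, hydride and Lewis-acid steps 8–11 and still fall to fluoride in step 12.

**Step 7**
Reactants: 12 drimenyl TBDPS ether; 13 (5S)-5-(d-menthyloxy)furan-2(5H)-one
Product: 14 C8–C14 coupled lactone
Conditions: Fe(acac)3 (30 mol %), PhSiH3, EtOH/(CH2OH)2, 60 °C; 13 (2 equiv)
Reagents that add atoms: none
Why: Iron-hydride H-atom-transfer Giese coupling (reductive olefin coupling): hydrogen adds to C7, the nucleophilic tertiary C8 radical adds to the butenolide β-carbon C14, and the α-acyl radical is reduced by divalent iron and protonated; C14 is set by attack anti to the C15 menthyloxy group, and C8 by bond formation on the α (equatorial) face of the decalin away from the axial C10 methyl group, which leaves the C8 methyl axial (β).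

**Step 8**
Reactants: 14 C8–C14 coupled lactone
Product: 16 13-hydroxymethyl lactone, via lithium lactone enolate 15 (not isolated)
Conditions: LiN(iPr)2, THF, −78 °C; CH2O (gas), −78 → −40 °C; AcOH
Reagents that add atoms: formaldehyde, C=O; lithium diisopropylamide, CC(C)N([Li])C(C)C (lithium stays only in 15)
Why: Lactone enolate aldol (hydroxymethylation): C13 is the only acidic position, and formaldehyde approaches anti to the bulky C14 substituent (CH2OH α, H-13 β); this centre only serves to place H-13 for step 14 and then vanishes.

**Step 9**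
Reactants: 16 13-hydroxymethyl lactone
Product: 18 12,16-diacetate, via bis(diisobutylaluminium) alkoxide 17 (not isolated)
Conditions: iBu2AlH (3 equiv), CH2Cl2, −78 °C; pyridine, DMAP (cat.), Ac2O, −78 → 0 °C
Reagents that add atoms: diisobutylaluminium hydride, CC(C)C[AlH]CC(C)C (aluminium stays only in 17); acetic anhydride, CC(=O)OC(C)=O
Why: Reductive acetylation of a lactone: at −78 °C the hydride stops at the tetrahedral aluminium lactolate, which is acetylated in situ together with the C12 alkoxide, so ring D never opens; C16 forms as an epimer mixture that converges in step 10, and the menthyl acetal and silyl ether are inert.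

**Step 10**
Reactants: 18 12,16-diacetate
Product: 19 16β-phenylselanyl acetal
Conditions: PhSeH (1.1 equiv), BF3·OEt2 (20 mol %), CH2Cl2, −78 °C
Reagents that add atoms: benzeneselenol, [SeH]c1ccccc1
Why: Lewis-acid selenoglycosidation of an anomeric acetate: catalytic BF3 at −78 °C ionises only the acyloxy acetal at C16 (the alkyl acetal at C15 and the primary acetate need stronger activation), and the oxocarbenium ion, covered on its α face by the participating C12 acetate, should take up PhSeH from the β face, which places selenium trans to CH2OAc and cis to H-13.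

**Step 11**
Reactants: 19 16β-phenylselanyl acetal
Product: 20 15α-acetoxy selenide
Conditions: Ac2O (10 equiv), TMSOTf (10 mol %), CH2Cl2, −40 → −20 °C
Reagents that add atoms: acetic anhydride, CC(=O)OC(C)=O
Why: Acetolysis of an alkyl furanoside-type acetal: the hard acylating species attacks the exocyclic menthyl oxygen rather than the soft selenium, menthyl acetate leaves, and acetate adds to the ring oxocarbenium ion at C15 anti to the bulky C14 substituent, which sets the 15α-acetate (trans to C8) while ring D stays closed and still saturated, so no furan can form.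

**Step 12**
Reactants: 20 15α-acetoxy selenide
Product: 21 C11 alcohol
Conditions: HF·pyridine, pyridine, THF, 0 → 23 °C
Reagents that add atoms: none
Why: Fluoride desilylation buffered with excess pyridine; the acetates and the O,Se-acetal are not fluoride-labile, and the buffer keeps the anomeric acetate from ionising next to the freed C11 hydroxyl.

**Step 13**
Reactants: 21 C11 alcohol
Product: 22 C11 aldehyde
Conditions: Dess–Martin periodinane, pyridine, CH2Cl2, 0 → 23 °C
Reagents that add atoms: none
Why: Dess–Martin oxidation: a neutral, buffered oxidation of the hindered primary alcohol that should leave the selenide and acetates alone; C9 keeps its configuration, and the equatorial formyl group is also the thermodynamic one.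

**Step 14**
Reactants: 22 C11 aldehyde
Product: 24 target CNP0170308.1, via selenoxide 23 (not isolated)
Conditions: mCPBA (1.0 equiv), CH2Cl2, −78 °C; iPr2NEt, −78 → 23 °C
Reagents that add atoms: 3-chloroperbenzoic acid, OOC(=O)c1cccc(Cl)c1 (oxygen stays only in 23)
Why: Selenoxide syn-elimination, as used for furanoid glycals: selenium is oxidised at −78 °C faster than any other group, and on warming the selenoxide takes its only β-hydrogen, the cis H-13, which forms C13=C16 regiospecifically under base-buffered, acid-free conditions that spare the C15 acetate, the now allylic C12 acetate and the aldehyde; C13 and C16 cease to be stereocentres and all others are those of the target.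

**Compound list**
1 | (R)-(−)-carvone, (5R)-2-methyl-5-(prop-1-en-2-yl)cyclohex-2-en-1-one | CC1=CC[C@@H](C(C)=C)CC1=O | starting material
2 | lithium cross-conjugated dienolate of 1 (C9–OLi, C9=C10; not isolated) | CC1=CC[C@@H](C(C)=C)C=C1O[Li] | intermediate
3 | 6-methylcarvone, (5R)-2,6-dimethyl-5-(prop-1-en-2-yl)cyclohex-2-en-1-one, drawn as the main (5R,6S) epimer with methyl trans to isopropenyl | CC1=CC[C@@H](C(C)=C)[C@H](C)C1=O | intermediate
4 | 1,3-diiodopropane | ICCCI | starting material
5 | lithium dienolate of 3 (C9–OLi, C9=C10 bearing methyl; not isolated) | CC1=CC[C@@H](C(C)=C)C(C)=C1O[Li] | intermediate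
6 | (5S,6S)-6-(3-iodopropyl)-2,6-dimethyl-5-(prop-1-en-2-yl)cyclohex-2-en-1-one, iodopropyl trans and methyl cis to isopropenyl | CC1=CC[C@@H](C(C)=C)[C@@](CCCI)(C)C1=O | intermediate
7 | tertiary C4 radical from H-atom transfer to the isopropenyl CH2 of 6 (not isolated) | CC1=CC[C@@H]([C](C)C)[C@@](CCCI)(C)C1=O | intermediate
8 | 11-nordrim-7-en-9-one, (4aS,8aS)-2,5,5,8a-tetramethyl-4a,5,6,7,8,8a-hexahydronaphthalen-1(4H)-one, trans-fused (H-5 α, C10 methyl β) | CC1=CC[C@H]2C(C)(C)CCC[C@]2(C)C1=O | intermediate
9 | drima-7,9(11)-diene (trans-fused, exocyclic C9=C11H2, C7=C8) | CC1=CC[C@H]2C(C)(C)CCC[C@]2(C)C1=C | intermediate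
10 | B-(drim-7-en-11-yl)-9-borabicyclo[3.3.1]nonane, H-9 α (not isolated) | CC1=CC[C@H]2C(C)(C)CCC[C@]2(C)[C@H]1CB1C2CCCC1CCC2 | intermediate
11 | (−)-drimenol, [(1S,4aS,8aS)-2,5,5,8a-tetramethyl-1,4,4a,5,6,7,8,8a-octahydronaphthalen-1-yl]methanol | CC1=CC[C@H]2C(C)(C)CCC[C@]2(C)[C@H]1CO | intermediate
12 | drimenyl tert-butyldiphenylsilyl ether | CC1=CC[C@H]2C(C)(C)CCC[C@]2(C)[C@H]1CO[Si](c1ccccc1)(c1ccccc1)C(C)(C)C | intermediate
13 | (5S)-5-(d-menthyloxy)furan-2(5H)-one | O=C1C=C[C@@H](O[C@H]2C[C@@H](C)CC[C@@H]2C(C)C)O1 | starting material
14 | coupled lactone: 5-(d-menthyloxy)dihydrofuran-2(3H)-one whose C4 (= C14, H α) carries drimane C8 (C8 methyl β-axial, C14 α-equatorial), menthyloxy on C15 trans to the drimane, C11–OTBDPS | C1C(=O)O[C@H](O[C@H]2C[C@@H](C)CC[C@@H]2C(C)C)[C@H]1[C@]1(C)CC[C@H]2C(C)(C)CCC[C@]2(C)[C@H]1CO[Si](c1ccccc1)(c1ccccc1)C(C)(C)C | intermediate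
15 | lithium enolate of 14 (C13=C16–OLi; not isolated) | C1=C(O[Li])O[C@H](O[C@H]2C[C@@H](C)CC[C@@H]2C(C)C)[C@H]1[C@]1(C)CC[C@H]2C(C)(C)CCC[C@]2(C)[C@H]1CO[Si](c1ccccc1)(c1ccccc1)C(C)(C)C | intermediate
16 | 13-hydroxymethyl lactone (C12H2OH α on C13, trans to the drimane on C14) | OC[C@@H]1C(=O)O[C@H](O[C@H]2C[C@@H](C)CC[C@@H]2C(C)C)[C@H]1[C@]1(C)CC[C@H]2C(C)(C)CCC[C@]2(C)[C@H]1CO[Si](c1ccccc1)(c1ccccc1)C(C)(C)C | intermediate
17 | bis(diisobutylaluminium) alkoxide of the C16 lactol and C12 alcohol (C16 epimers; not isolated) | CC(C)C[Al](CC(C)C)OC[C@@H]1C(O[Al](CC(C)C)CC(C)C)O[C@H](O[C@H]2C[C@@H](C)CC[C@@H]2C(C)C)[C@H]1[C@]1(C)CC[C@H]2C(C)(C)CCC[C@]2(C)[C@H]1CO[Si](c1ccccc1)(c1ccccc1)C(C)(C)C | intermediate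
18 | 12,16-diacetate: tetrahydrofuran with C16–OAc (epimers), C13–CH2OAc (α), C15–O-d-menthyl (α), C11–OTBDPS | CC(=O)OC[C@@H]1C(OC(C)=O)O[C@H](O[C@H]2C[C@@H](C)CC[C@@H]2C(C)C)[C@H]1[C@]1(C)CC[C@H]2C(C)(C)CCC[C@]2(C)[C@H]1CO[Si](c1ccccc1)(c1ccccc1)C(C)(C)C | intermediate
19 | 16β-phenylselanyl acetal (SePh trans to CH2OAc, cis to H-13), C15–O-d-menthyl retained | CC(=O)OC[C@@H]1[C@@H]([Se]c2ccccc2)O[C@H](O[C@H]2C[C@@H](C)CC[C@@H]2C(C)C)[C@H]1[C@]1(C)CC[C@H]2C(C)(C)CCC[C@]2(C)[C@H]1CO[Si](c1ccccc1)(c1ccccc1)C(C)(C)C | intermediate
20 | 15α-acetoxy-16β-phenylselanyl tetrahydrofuran, C12–OAc, C11–OTBDPS | CC(=O)OC[C@@H]1[C@@H]([Se]c2ccccc2)O[C@H](OC(C)=O)[C@H]1[C@]1(C)CC[C@H]2C(C)(C)CCC[C@]2(C)[C@H]1CO[Si](c1ccccc1)(c1ccccc1)C(C)(C)C | intermediate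
21 | C11 alcohol of 20 | CC(=O)OC[C@@H]1[C@@H]([Se]c2ccccc2)O[C@H](OC(C)=O)[C@H]1[C@]1(C)CC[C@H]2C(C)(C)CCC[C@]2(C)[C@H]1CO | intermediate
22 | C11 aldehyde (formyl β-equatorial on C9) | CC(=O)OC[C@@H]1[C@@H]([Se]c2ccccc2)O[C@H](OC(C)=O)[C@H]1[C@]1(C)CC[C@H]2C(C)(C)CCC[C@]2(C)[C@H]1C=O | intermediate
23 | C16 selenoxide of 22 (not isolated) | CC(=O)OC[C@@H]1[C@@H]([Se](=O)c2ccccc2)O[C@H](OC(C)=O)[C@H]1[C@]1(C)CC[C@H]2C(C)(C)CCC[C@]2(C)[C@H]1C=O | intermediate
24 | CNP0170308.1: 12,15α-diacetoxy-15,16-epoxy-11,12-seco-spongi-13(16)-en-11-al (H-5 α, H-9 α, H-14 α, C8 and C10 methyls β) | CC(=O)OCC1=CO[C@H](OC(C)=O)[C@H]1[C@]1(C)CC[C@H]2C(C)(C)CCC[C@]2(C)[C@H]1C=O | target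

**Totals**
Total step count: 14. Longest linear sequence: 14 steps, from (R)-carvone.

**Steps most likely to fail**

1. Step 3 (labelled step). The manganese hydride may transfer hydrogen to the C7=C8 enone or reduce it conjugatively. The C4 radical may also be hydrogenated, or the C3–I bond hydrodeiodinated or β-eliminated at nickel, before the two ends meet. The fallback sets out from 3 and comes back at 8, and it replaces the nickel-mediated alkyl–alkyl union by a polarity-matched radical conjugate addition with a removable ester. Enolate 5 is alkylated with methyl 2-(bromomethyl)acrylate, again anti to isopropenyl, to give the acrylate-armed enone F1. Fe(acac)3/PhSiH3 in EtOH generates the same C4 radical, which closes ring A by 6-endo Giese addition to the acrylate CH2 (C3) and gives the bicyclic C2 ester F2. LiOH gives the acid F3, and N-hydroxyphthalimide with diisopropylcarbodiimide gives the N-(acyloxy)phthalimide F4. Visible-light reductive decarboxylation (Ru(bpy)3(PF6)2, Hantzsch ester, iPr2NEt) then removes the C2 carboxyl group and delivers 8.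

2. Step 7. The hindered C8 radical may be reduced (net hydrogenation) or may hand its hydrogen back (alkene isomerisation) faster than it adds to the butenolide, and facial control at C8 may erode at 60 °C. The fallback sets out from 12 and comes back at 14, and it changes the radical source so that no metal hydride is present. Mukaiyama hydration (Mn(dpm)3, PhSiH3, O2, iPrOH) gives the tertiary C8 alcohol F5. Methyl chlorooxoacetate with Et3N and DMAP gives the methyl oxalate F6, and aqueous CsOH gives the caesium oxalate F7. Photoredox double decarboxylation (Ir[dF(CF3)ppy]2(dtbbpy)PF6, blue light, H2O, DME/DMF, 23 °C) in the presence of 13 generates the same C8 radical and gives 14.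

3. Step 11. Ionisation may occur at C16 with loss of the phenylselanyl group. Endocyclic C–O cleavage, or loss of H-14 from the C15 cation, may also compete with clean exchange of the menthyloxy group. The fallback sets out from 18 and comes back at 20, and it performs the acid step before any selenium is present. Classical acetolysis of 18 (Ac2O/AcOH, catalytic H2SO4, 0 °C) gives the 12,15,16-triacetate F8. One equivalent of PhSeH with catalytic BF3·OEt2 at −78 °C then substitutes the anomeric acetate at C16, which is assisted by the neighbouring C12 acetate and is not flanked by the neopentyl-like C14, and gives 20.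

**Further compounds**
F1 | step 3 | (5S,6S)-configured 6-[2-(methoxycarbonyl)allyl]-2,6-dimethyl-5-(prop-1-en-2-yl)cyclohex-2-en-1-one | CC1=CC[C@@H](C(C)=C)[C@@](CC(=C)C(=O)OC)(C)C1=O
F2 | step 3 | methyl 9-oxo-11-nordrim-7-ene-2-carboxylate (C2 epimers) | CC1=CC[C@H]2C(C)(C)CC(C(=O)OC)C[C@]2(C)C1=O
F3 | step 3 | 9-oxo-11-nordrim-7-ene-2-carboxylic acid (C2 epimers) | CC1=CC[C@H]2C(C)(C)CC(C(=O)O)C[C@]2(C)C1=O
F4 | step 3 | N-(acyloxy)phthalimide of F3 | CC1=CC[C@H]2C(C)(C)CC(C(=O)ON3C(=O)c4ccccc4C3=O)C[C@]2(C)C1=O
F5 | step 7 | 11-(tert-butyldiphenylsilyloxy)driman-8α-ol | O[C@]1(C)CC[C@H]2C(C)(C)CCC[C@]2(C)[C@H]1CO[Si](c1ccccc1)(c1ccccc1)C(C)(C)C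
F6 | step 7 | methyl oxalate of F5 | COC(=O)C(=O)O[C@]1(C)CC[C@H]2C(C)(C)CCC[C@]2(C)[C@H]1CO[Si](c1ccccc1)(c1ccccc1)C(C)(C)C
F7 | step 7 | caesium oxalate of F5 | [Cs+].[O-]C(=O)C(=O)O[C@]1(C)CC[C@H]2C(C)(C)CCC[C@]2(C)[C@H]1CO[Si](c1ccccc1)(c1ccccc1)C(C)(C)C
F8 | step 11 | 12,15α,16-triacetate (C16 epimers), C11–OTBDPS | CC(=O)OC[C@@H]1C(OC(C)=O)O[C@H](OC(C)=O)[C@H]1[C@]1(C)CC[C@H]2C(C)(C)CCC[C@]2(C)[C@H]1CO[Si](c1ccccc1)(c1ccccc1)C(C)(C)C
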